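**Plan**

Labels: upper chroman O1–C2–C3–C4 fused to ring A, ring B on C3, ring C (C1c–C6c) on C4 through C1c; lower chroman O1′–C2′–C3′–C4′ fused to ring D, C3′ on C6c.
Retrosynthesis cuts O1–C2 and C3–C4 (ring A ortho-quinone methide plus ring B arylacetaldehyde), then C4–C4a (ring A aryllithium plus ring C aldehyde), then O1′–C2′ (Mitsunobu), C2′–C3′ (one-carbon homologation at boron), and finally C6c–C3′ together with C4′–C4a′.
Enabling feature: C3′ carries ring C through C6c, which is meta to both ring C oxygens and so is reachable only as a bromide-derived organometallic, and carries the benzylic CH2 (C4′) of ring D. This aryl–CH(B)–CH2–aryl unit is what a vinylboron conjunctive coupling delivers, with boron sitting where C2′ is to be added.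
Forward: ring C bromide, vinyl–B(pin) and ring D triflate are joined; homologation/oxidation and Mitsunobu closure give the lower chroman; the unmasked ring C aldehyde takes up ring A; a formal [4+2] of the derived ortho-quinone methide closes the upper chroman; reduction and hydrogenolysis finish.
Stereochemistry: C3′ (R) comes from the chiral bisphosphine in the coupling and is carried through with retention; C3 (R) and C4 (S), trans, come from a prolinol-silyl-ether enamine adding to the ortho-quinone methide under catalyst control.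

Key step: step 10

Remark: the hand of the MandyPhos ligand and of the prolinol catalyst is assigned by analogy with simple substrates; if a model reaction shows the opposite sense, the mirror-image ligand or catalyst is used.

**Route**

Step 1
Reactants: 1 1-bromo-3,5-dimethoxybenzene
Product: 3 2-bromo-4,6-dimethoxybenzaldehyde, via iminium chloride 2 (not isolated)
Conditions: POCl3, DMF, 0 → 90 °C; then ice/H2O
Reagents that add atoms: N,N-dimethylformamide CN(C)C=O; water O
Why: Vilsmeier–Haack formylation should attack the position para to one methoxy group and ortho to the other (the two such positions are equivalent, the site between the methoxy groups being more hindered), and hydrolysis of iminium salt 2 releases the aldehyde.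

Step 2
Reactants: 3 2-bromo-4,6-dimethoxybenzaldehyde
Product: 4 2-bromo-4,6-dihydroxybenzaldehyde
Conditions: BBr3, CH2Cl2, −78 °C → rt; then H2O
Reagents that add atoms: none
Why: Lewis-acid ether cleavage with BBr3 should remove both O-methyl groups without touching the aryl bromide or the aldehyde, so that the two phenols can afterwards be told apart by their hydrogen bonding.

Step 3
Reactants: 4 2-bromo-4,6-dihydroxybenzaldehyde
Product: 5 4-(benzyloxy)-2-bromo-6-hydroxybenzaldehyde
Conditions: BnBr (1.05 equiv), NaHCO3, MeCN, 80 °C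
Reagents that add atoms: benzyl bromide BrCc1ccccc1
Why: Williamson etherification with a weak base should take place only at the 4-hydroxyl, because the 6-hydroxyl is held in a hydrogen bond to the aldehyde oxygen, the usual selectivity of 2,4-dihydroxybenzaldehydes.

Step 4
Reactants: 5 4-(benzyloxy)-2-bromo-6-hydroxybenzaldehyde
Product: 6 4-(benzyloxy)-2-bromo-6-methoxybenzaldehyde
Conditions: MeI, K2CO3, DMF, rt
Reagents that add atoms: iodomethane CI
Why: Williamson methylation of the remaining chelated phenol proceeds once a stronger base in a dipolar solvent breaks the hydrogen bond.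

Step 5
Reactants: 6 4-(benzyloxy)-2-bromo-6-methoxybenzaldehyde
Product: 7 2-[4-(benzyloxy)-2-bromo-6-methoxyphenyl]-1,3-dioxolane
Conditions: ethylene glycol, p-TsOH (cat.), toluene, reflux, azeotropic removal of water
Reagents that add atoms: ethylene glycol OCCO
Why: acid-catalysed acetalisation driven by water removal masks the aldehyde as a cyclic acetal that tolerates organolithium reagents, basic peroxide, fluoride and Mitsunobu conditions and is more robust on silica than a dimethyl acetal.

Step 6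
Reactants: 8 2,4-dihydroxybenzaldehyde
Product: 9 4-(benzyloxy)-2-hydroxybenzaldehyde
Conditions: BnBr (1.05 equiv), NaHCO3, MeCN, 80 °C
Reagents that add atoms: benzyl bromide BrCc1ccccc1
Why: the same hydrogen-bond-controlled Williamson etherification as in step 3 benzylates only the 4-hydroxyl.

Step 7
Reactants: 9 4-(benzyloxy)-2-hydroxybenzaldehyde
Product: 10 4-(benzyloxy)-2-{[2-(trimethylsilyl)ethoxy]methoxy}benzaldehyde
Conditions: NaH, DMF, 0 °C; then SEMCl, 0 °C → rt
Reagents that add atoms: 2-(trimethylsilyl)ethoxymethyl chloride ClCOCC[Si](C)(C)C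
Why: O-alkylation of the sodium phenoxide installs an acetal-type ether that cannot migrate between neighbouring oxygens in the next step and can later be removed by fluoride without acid, which the dioxolane on ring C would not survive.

Step 8
Reactants: 10 4-(benzyloxy)-2-{[2-(trimethylsilyl)ethoxy]methoxy}benzaldehyde
Product: 12 4-(benzyloxy)-2-{[2-(trimethylsilyl)ethoxy]methoxy}phenol, via aryl formate 11 (not isolated)
Conditions: mCPBA, CH2Cl2, 0 °C → rt; then Et3N, MeOH, rt
Reagents that add atoms: 3-chloroperoxybenzoic acid O=C(OO)c1cccc(Cl)c1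
Why: in this Baeyer–Villiger (Dakin-type) oxidation the aryl group, activated by ortho and para alkoxy groups, should migrate in preference to hydrogen, and formate 11 is methanolysed in the same flask.

Step 9
Reactants: 12 4-(benzyloxy)-2-{[2-(trimethylsilyl)ethoxy]methoxy}phenol
Product: 13 4-(benzyloxy)-2-{[2-(trimethylsilyl)ethoxy]methoxy}phenyl trifluoromethanesulfonate
Conditions: Tf2O, pyridine, CH2Cl2, 0 °C
Reagents that add atoms: trifluoromethanesulfonic anhydride O=S(=O)(OS(=O)(=O)C(F)(F)F)C(F)(F)F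
Why: O-sulfonylation of the phenol is routine and gives the halide-free electrophile that the coupling requires.

Step 10
Reactants: 7 2-[4-(benzyloxy)-2-bromo-6-methoxyphenyl]-1,3-dioxolane; 14 vinylboronic acid pinacol ester; 13 4-(benzyloxy)-2-{[2-(trimethylsilyl)ethoxy]methoxy}phenyl trifluoromethanesulfonate
Product: 17 2-{(1R)-1-[5-(benzyloxy)-2-(1,3-dioxolan-2-yl)-3-methoxyphenyl]-2-[4-(benzyloxy)-2-{[2-(trimethylsilyl)ethoxy]methoxy}phenyl]ethyl}-4,4,5,5-tetramethyl-1,3,2-dioxaborolane, via aryllithium 15 (not isolated), via boron ate complex 16 (not isolated)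
Conditions: n-BuLi, THF, −78 °C; 14, −78 °C → rt; evaporate; Pd(OAc)2 (2 mol%), (Sp,Sp)-MandyPhos [1,1′-bis(diphenylphosphino)-2,2′-bis(α-dimethylaminobenzyl)ferrocene] (2.4 mol%), 13, THF, 60 °C
Reagents that add atoms: none
Why: Bromine–lithium exchange on 7 gives aryllithium 15, which adds to boron of 14 to form the four-coordinate ate complex 16; oxidative addition of triflate 13 to zerovalent palladium then gives a cationic arylpalladium species (divalent palladium) that binds the vinyl group of 16 and triggers a 1,2-shift of the ring C aryl from boron to the α-carbon anti to the metal (forming C6c–C3′), after which reductive elimination joins the terminal carbon to ring D (forming C4′–C4a′) and leaves the pinacol boronic ester on C3′. The closest known reaction type is the palladium/MandyPhos-catalysed enantioselective conjunctive cross-coupling of aryllithium-derived vinylboron ate complexes with aryl triflates. No ring is closed in this step. The C3′ stereocentre is set under catalyst control, the chiral bisphosphine on palladium selecting the face of the bound vinyl group at which the metalate shift occurs, and the ligand enantiomer is chosen to give the (R)-boronic ester. The step needs the conjunctive pathway to outrun direct Suzuki-type aryl or vinyl transfer and needs high enantioselectivity; this is secured by the triflate leaving group and a halide-free ate complex (exchange with n-BuLi leaves only volatile 1-bromobutane, removed with the solvent), by the pinacol ester, and by each aryl partner carrying only one ortho substituent.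

Step 11
Reactants: 17 the (R)-boronic ester of step 10
Product: 19 (2R)-2-[5-(benzyloxy)-2-(1,3-dioxolan-2-yl)-3-methoxyphenyl]-3-[4-(benzyloxy)-2-{[2-(trimethylsilyl)ethoxy]methoxy}phenyl]propan-1-ol, via homologated boronic ester 18 (not isolated)
Conditions: BrCH2Cl, n-BuLi, THF, −78 °C → rt; then NaOH, H2O2, THF/H2O, 0 °C → rt
Reagents that add atoms: bromochloromethane ClCBr; hydrogen peroxide OO
Why: in this Matteson homologation (chloromethyl)lithium made in the flask adds to boron and the secondary benzylic carbon migrates with retention to insert C2′, after which oxidation of the primary C–B bond gives the alcohol without touching C3′.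

Step 12
Reactants: 19 the primary alcohol of step 11
Product: 20 5-(benzyloxy)-2-{(2R)-2-[5-(benzyloxy)-2-(1,3-dioxolan-2-yl)-3-methoxyphenyl]-3-hydroxypropyl}phenol
Conditions: Bu4NF, THF, 60 °C
Reagents that add atoms: none
Why: fluoride attack at silicon fragments the SEM ether (loss of ethylene and formaldehyde) and frees the ring D phenol under non-acidic conditions that leave the dioxolane and the benzyl ethers alone.

Step 13
Reactants: 20 the phenol alcohol of step 12
Product: 22 4-(benzyloxy)-2-[(3R)-7-(benzyloxy)-3,4-dihydro-2H-chromen-3-yl]-6-methoxybenzaldehyde, via chroman acetal 21 (not isolated)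
Conditions: PPh3, DIAD, THF, 0 °C → rt; then 1 M HCl, rt
Reagents that add atoms: water O
Why: Mitsunobu etherification lets the phenol displace the activated primary alcohol in a 6-exo-tet closure that forms O1′–C2′ without involving C3′, and dilute acid added to the same flask hydrolyses the dioxolane of 21 to the aldehyde.

Step 14
Reactants: 23 3-(benzyloxy)phenol
Product: 24 5-(benzyloxy)-2-iodophenol
Conditions: I2, NaHCO3, THF/H2O, 0 °C → rt
Reagents that add atoms: iodine II
Why: electrophilic iodination of the phenol under bicarbonate should occur ortho to the hydroxyl and para to the benzyloxy group, the less hindered of the doubly activated positions, as known for 3-alkoxyphenols.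

Step 15
Reactants: 24 5-(benzyloxy)-2-iodophenol; 22 the ring C aldehyde of step 13
Product: 26 5-(benzyloxy)-2-[{4-(benzyloxy)-2-[(3R)-7-(benzyloxy)-3,4-dihydro-2H-chromen-3-yl]-6-methoxyphenyl}(hydroxy)methyl]phenol, via dilithio phenoxide 25 (not isolated)
Conditions: 24 (2.5 equiv), n-BuLi (5 equiv), THF, −78 → −40 °C; then 22, −78 → 0 °C; H2O
Reagents that add atoms: none
Why: O-deprotonation followed by iodine–lithium exchange gives a protecting-group-free ortho-lithiated phenoxide that adds 1,2 to the hindered aldehyde and forms C4–C4a, the new carbinol centre arising as a mixture that is of no consequence because it becomes trigonal in step 19.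

Step 16
Reactants: 26 the ortho-hydroxybenzhydrol of step 15
Product: 27 5-(benzyloxy)-2-[{4-(benzyloxy)-2-[(3R)-7-(benzyloxy)-3,4-dihydro-2H-chromen-3-yl]-6-methoxyphenyl}(4-methylbenzenesulfonyl)methyl]phenol
Conditions: p-TolSO2H, CH2Cl2, rt
Reagents that add atoms: 4-methylbenzenesulfinic acid Cc1ccc(cc1)S(=O)O
Why: the sulfinic acid ionises the doubly activated benzhydrol and the sulfinate captures the cation at sulfur (SN1 substitution), giving a sulfone that releases the ortho-quinone methide under mild base.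

Step 17
Reactants: 28 2,3-dihydroxy-4-methoxybenzaldehyde
Product: 29 2,3-bis(benzyloxy)-4-methoxybenzaldehyde
Conditions: BnBr (2.5 equiv), K2CO3, DMF, 60 °C
Reagents that add atoms: benzyl bromide BrCc1ccccc1
Why: exhaustive Williamson benzylation protects the catechol of ring B in a form removed only in the last step.

Step 18
Reactants: 29 2,3-bis(benzyloxy)-4-methoxybenzaldehyde
Product: 31 2-[2,3-bis(benzyloxy)-4-methoxyphenyl]acetaldehyde, via enol ether 30 (not isolated)
Conditions: (MeOCH2)PPh3Cl, KOt-Bu, THF, 0 °C → rt; then 2 M HCl, THF, rt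
Reagents that add atoms: (methoxymethyl)triphenylphosphonium chloride COC[P+](c1ccccc1)(c1ccccc1)c1ccccc1.[Cl-]; water O
Why: Wittig methoxymethylenation followed by acid hydrolysis of enol ether 30 is the standard one-carbon homologation of an aryl aldehyde to the arylacetaldehyde, which is used at once.

Step 19
Reactants: 27 the sulfone of step 16; 31 2-[2,3-bis(benzyloxy)-4-methoxyphenyl]acetaldehyde
Product: 33 (3R,4S)-7-(benzyloxy)-4-{4-(benzyloxy)-2-[(3R)-7-(benzyloxy)-3,4-dihydro-2H-chromen-3-yl]-6-methoxyphenyl}-3-[2,3-bis(benzyloxy)-4-methoxyphenyl]-3,4-dihydro-2H-chromen-2-ol, via ortho-quinone methide 32 (not isolated)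
Conditions: (R)-α,α-diphenylprolinol trimethylsilyl ether (20 mol%), NaHCO3, CH2Cl2/H2O, 0 °C → rt
Reagents that add atoms: none
Why: base-induced 1,4-elimination of sulfinate gives (E)-ortho-quinone methide 32, to which the enamine of 31 adds in a formal inverse-demand [4+2] (Michael addition forming C3–C4, then hemiacetalisation forming O1–C2), the diphenyl(silyloxy)methyl group of the catalyst shielding one enamine face so that C3 is set as R and the anti approach to the methide carbon sets C4 as S, the trans arrangement known for amine-catalysed additions of aldehydes to ortho-quinone methides.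

Step 20
Reactants: 33 the lactol of step 19
Product: 34 (3R,4S)-7-(benzyloxy)-4-{4-(benzyloxy)-2-[(3R)-7-(benzyloxy)-3,4-dihydro-2H-chromen-3-yl]-6-methoxyphenyl}-3-[2,3-bis(benzyloxy)-4-methoxyphenyl]-3,4-dihydro-2H-chromene
Conditions: Et3SiH, TFA, CH2Cl2, 0 °C
Reagents that add atoms: none
Why: ionic hydrogenation ionises the lactol to a cyclic oxocarbenium ion that the silane reduces at C2, and any enolisation through the 4H-chromene can only return C3 to the more stable trans arrangement that is wanted.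

Step 21
Reactants: 34 the pentabenzyl ether of step 20
Product: 35 (3R,4S)-3-(2,3-dihydroxy-4-methoxyphenyl)-4-{4-hydroxy-2-[(3R)-7-hydroxy-3,4-dihydro-2H-chromen-3-yl]-6-methoxyphenyl}-3,4-dihydro-2H-chromen-7-ol
Conditions: H2 (1 atm), Pd/C (10 wt% Pd on carbon), THF/MeOH, rt, work-up under argon
Reagents that add atoms: none
Why: catalytic hydrogenolysis cleaves the five benzyl aryl ethers, while the chroman C–O bonds (not benzylic) and the three C–H stereocentres are inert.

**Compound list**

1 | 1-bromo-3,5-dimethoxybenzene | COc1cc(Br)cc(OC)c1 | starting material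
2 | N-[(2-bromo-4,6-dimethoxyphenyl)methylidene]-N-methylmethanaminium chloride | C[N+](C)=Cc1c(Br)cc(OC)cc1OC.[Cl-] | intermediate
3 | 2-bromo-4,6-dimethoxybenzaldehyde | COc1cc(Br)c(C=O)c(OC)c1 | intermediate
4 | 2-bromo-4,6-dihydroxybenzaldehyde | O=Cc1c(O)cc(O)cc1Br | intermediate
5 | 4-(benzyloxy)-2-bromo-6-hydroxybenzaldehyde | O=Cc1c(O)cc(OCc2ccccc2)cc1Br | intermediate
6 | 4-(benzyloxy)-2-bromo-6-methoxybenzaldehyde | COc1cc(OCc2ccccc2)cc(Br)c1C=O | intermediate
7 | 2-[4-(benzyloxy)-2-bromo-6-methoxyphenyl]-1,3-dioxolane | COc1cc(OCc2ccccc2)cc(Br)c1C1OCCO1 | intermediate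
8 | 2,4-dihydroxybenzaldehyde | O=Cc1ccc(O)cc1O | starting material
9 | 4-(benzyloxy)-2-hydroxybenzaldehyde | O=Cc1ccc(OCc2ccccc2)cc1O | intermediate
10 | 4-(benzyloxy)-2-{[2-(trimethylsilyl)ethoxy]methoxy}benzaldehyde | O=Cc1ccc(OCc2ccccc2)cc1OCOCC[Si](C)(C)C | intermediate
11 | 4-(benzyloxy)-2-{[2-(trimethylsilyl)ethoxy]methoxy}phenyl formate | O=COc1ccc(OCc2ccccc2)cc1OCOCC[Si](C)(C)C | intermediate
12 | 4-(benzyloxy)-2-{[2-(trimethylsilyl)ethoxy]methoxy}phenol | Oc1ccc(OCc2ccccc2)cc1OCOCC[Si](C)(C)C | intermediate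
13 | 4-(benzyloxy)-2-{[2-(trimethylsilyl)ethoxy]methoxy}phenyl trifluoromethanesulfonate | O=S(=O)(Oc1ccc(OCc2ccccc2)cc1OCOCC[Si](C)(C)C)C(F)(F)F | intermediate
14 | vinylboronic acid pinacol ester (2-ethenyl-4,4,5,5-tetramethyl-1,3,2-dioxaborolane) | C=CB1OC(C)(C)C(C)(C)O1 | starting material
15 | [5-(benzyloxy)-2-(1,3-dioxolan-2-yl)-3-methoxyphenyl]lithium | [Li]c1cc(OCc2ccccc2)cc(OC)c1C1OCCO1 | intermediate
16 | lithium [5-(benzyloxy)-2-(1,3-dioxolan-2-yl)-3-methoxyphenyl](ethenyl)(pinacolato)borate | [Li+].C=C[B-]1(c2cc(OCc3ccccc3)cc(OC)c2C2OCCO2)OC(C)(C)C(C)(C)O1 | intermediate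
17 | 2-{(1R)-1-[5-(benzyloxy)-2-(1,3-dioxolan-2-yl)-3-methoxyphenyl]-2-[4-(benzyloxy)-2-{[2-(trimethylsilyl)ethoxy]methoxy}phenyl]ethyl}-4,4,5,5-tetramethyl-1,3,2-dioxaborolane | COc1cc(OCc2ccccc2)cc([C@@H](Cc2ccc(OCc3ccccc3)cc2OCOCC[Si](C)(C)C)B2OC(C)(C)C(C)(C)O2)c1C1OCCO1 | intermediate
18 | 2-{(2R)-2-[5-(benzyloxy)-2-(1,3-dioxolan-2-yl)-3-methoxyphenyl]-3-[4-(benzyloxy)-2-{[2-(trimethylsilyl)ethoxy]methoxy}phenyl]propyl}-4,4,5,5-tetramethyl-1,3,2-dioxaborolane | COc1cc(OCc2ccccc2)cc([C@@H](Cc2ccc(OCc3ccccc3)cc2OCOCC[Si](C)(C)C)CB2OC(C)(C)C(C)(C)O2)c1C1OCCO1 | intermediate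
19 | (2R)-2-[5-(benzyloxy)-2-(1,3-dioxolan-2-yl)-3-methoxyphenyl]-3-[4-(benzyloxy)-2-{[2-(trimethylsilyl)ethoxy]methoxy}phenyl]propan-1-ol | COc1cc(OCc2ccccc2)cc([C@@H](Cc2ccc(OCc3ccccc3)cc2OCOCC[Si](C)(C)C)CO)c1C1OCCO1 | intermediate
20 | 5-(benzyloxy)-2-{(2R)-2-[5-(benzyloxy)-2-(1,3-dioxolan-2-yl)-3-methoxyphenyl]-3-hydroxypropyl}phenol | COc1cc(OCc2ccccc2)cc([C@@H](Cc2ccc(OCc3ccccc3)cc2O)CO)c1C1OCCO1 | intermediate
21 | (3R)-7-(benzyloxy)-3-[5-(benzyloxy)-2-(1,3-dioxolan-2-yl)-3-methoxyphenyl]-3,4-dihydro-2H-chromene | COc1cc(OCc2ccccc2)cc([C@@H]2COc3cc(OCc4ccccc4)ccc3C2)c1C1OCCO1 | intermediate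
22 | 4-(benzyloxy)-2-[(3R)-7-(benzyloxy)-3,4-dihydro-2H-chromen-3-yl]-6-methoxybenzaldehyde | COc1cc(OCc2ccccc2)cc([C@@H]2COc3cc(OCc4ccccc4)ccc3C2)c1C=O | intermediate
23 | 3-(benzyloxy)phenol | Oc1cccc(OCc2ccccc2)c1 | starting material
24 | 5-(benzyloxy)-2-iodophenol | Oc1cc(OCc2ccccc2)ccc1I | intermediate
25 | lithium 5-(benzyloxy)-2-lithiophenolate | [Li]Oc1cc(OCc2ccccc2)ccc1[Li] | intermediate
26 | 5-(benzyloxy)-2-[{4-(benzyloxy)-2-[(3R)-7-(benzyloxy)-3,4-dihydro-2H-chromen-3-yl]-6-methoxyphenyl}(hydroxy)methyl]phenol, both carbinol epimers | COc1cc(OCc2ccccc2)cc([C@@H]2COc3cc(OCc4ccccc4)ccc3C2)c1C(O)c1ccc(OCc2ccccc2)cc1O | intermediate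
27 | 5-(benzyloxy)-2-[{4-(benzyloxy)-2-[(3R)-7-(benzyloxy)-3,4-dihydro-2H-chromen-3-yl]-6-methoxyphenyl}(4-methylbenzenesulfonyl)methyl]phenol, both epimers at the sulfonyl carbon | COc1cc(OCc2ccccc2)cc([C@@H]2COc3cc(OCc4ccccc4)ccc3C2)c1C(c1ccc(OCc2ccccc2)cc1O)S(=O)(=O)c1ccc(C)cc1 | intermediate
28 | 2,3-dihydroxy-4-methoxybenzaldehyde | COc1ccc(C=O)c(O)c1O | starting material
29 | 2,3-bis(benzyloxy)-4-methoxybenzaldehyde | COc1ccc(C=O)c(OCc2ccccc2)c1OCc1ccccc1 | intermediate
30 | 2,3-bis(benzyloxy)-4-methoxy-1-(2-methoxyethenyl)benzene, E/Z mixture | COC=Cc1ccc(OC)c(OCc2ccccc2)c1OCc1ccccc1 | intermediate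
31 | 2-[2,3-bis(benzyloxy)-4-methoxyphenyl]acetaldehyde | COc1ccc(CC=O)c(OCc2ccccc2)c1OCc1ccccc1 | intermediate
32 | (6E)-3-(benzyloxy)-6-({4-(benzyloxy)-2-[(3R)-7-(benzyloxy)-3,4-dihydro-2H-chromen-3-yl]-6-methoxyphenyl}methylidene)cyclohexa-2,4-dien-1-one | COc1cc(OCc2ccccc2)cc([C@@H]2COc3cc(OCc4ccccc4)ccc3C2)c1/C=C1\C=CC(OCc2ccccc2)=CC1=O | intermediate
33 | (3R,4S)-7-(benzyloxy)-4-{4-(benzyloxy)-2-[(3R)-7-(benzyloxy)-3,4-dihydro-2H-chromen-3-yl]-6-methoxyphenyl}-3-[2,3-bis(benzyloxy)-4-methoxyphenyl]-3,4-dihydro-2H-chromen-2-ol, both C2 epimers | COc1ccc([C@@H]2C(O)Oc3cc(OCc4ccccc4)ccc3[C@H]2c2c(OC)cc(OCc4ccccc4)cc2[C@@H]2COc3cc(OCc4ccccc4)ccc3C2)c(OCc2ccccc2)c1OCc1ccccc1 | intermediate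
34 | (3R,4S)-7-(benzyloxy)-4-{4-(benzyloxy)-2-[(3R)-7-(benzyloxy)-3,4-dihydro-2H-chromen-3-yl]-6-methoxyphenyl}-3-[2,3-bis(benzyloxy)-4-methoxyphenyl]-3,4-dihydro-2H-chromene | COc1ccc([C@@H]2COc3cc(OCc4ccccc4)ccc3[C@H]2c2c(OC)cc(OCc4ccccc4)cc2[C@@H]2COc3cc(OCc4ccccc4)ccc3C2)c(OCc2ccccc2)c1OCc1ccccc1 | intermediate
35 | (3R,4S)-3-(2,3-dihydroxy-4-methoxyphenyl)-4-{4-hydroxy-2-[(3R)-7-hydroxy-3,4-dihydro-2H-chromen-3-yl]-6-methoxyphenyl}-3,4-dihydro-2H-chromen-7-ol | COc1ccc([C@@H]2COc3cc(O)ccc3[C@H]2c2c(OC)cc(O)cc2[C@@H]2COc3cc(O)ccc3C2)c(O)c1O | target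

**Count and risks**

Total step count: 21. Longest linear sequence: 14 steps (steps 1–5, 10–13, 15, 16, 19–21).

Step 10. The ortho-acetal on the migrating aryl may slow the metalate shift, so that direct aryl or vinyl transfer to palladium and protodeboronation take over, or the enantioselectivity may erode. The fallback replaces the catalytic three-component coupling by reagent-controlled lithiation–borylation; it sets out from 7 and 10 and comes back to the route at 17. Bromide 7 would be lithiated (n-BuLi, THF, −78 °C, through 15) and quenched with i-PrOB(pin) to give the aryl pinacol boronic ester F1. Aldehyde 10 would be methylenated (Ph3PCH3Br, KOt-Bu) to the styrene F2, hydroborated with 9-borabicyclo[3.3.1]nonane to the B-alkylborane F3 and oxidised (NaOH, H2O2) to the 2-arylethanol F4, which would be acylated with 2,4,6-triisopropylbenzoyl chloride (Et3N, DMAP) to the hindered benzoate F5. Deprotonation of F5 next to oxygen with s-BuLi and (−)-sparteine (Et2O, −78 °C) should give the configurationally stable (S)-α-lithiated benzoate F6, which F1 traps with retention as the boron ate complex F7. On warming with MgBr2·OEt2 the ring C aryl should migrate from boron to carbon with inversion and expel the benzoate, which delivers 17.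

Step 19. The enamine may add to the hindered ortho-quinone methide with poor facial selectivity (a mismatch with C3′ cannot be excluded), while self-aldol condensation of 31 and hydration of 32 compete. The fallback changes from enamine to Lewis-base ester-enolate catalysis; it sets out from 27 and 31 and comes back at 33. Aldehyde 31 would be oxidised (NaClO2, NaH2PO4, 2-methyl-2-butene; Pinnick oxidation) to the arylacetic acid F8 and activated in the flask with pivaloyl chloride and i-Pr2NEt as the mixed anhydride F9. A chiral isothiourea (HyperBTM) should turn F9 into an ammonium enolate that adds to 32, released from 27 by the same amine base, and lactonises to the trans-dihydrocoumarin F10, whose C3 can be equilibrated to trans with base if needed. Reduction with i-Bu2AlH (CH2Cl2, −78 °C) then gives lactol 33.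

Step 16. The doubly activated benzhydryl cation may be consumed by Friedel–Crafts oligomerisation before sulfinate captures it, or the sulfone may ionise again during isolation. The fallback generates the quinone methide by oxidation instead of elimination; it sets out from 26 and comes back at 33. Ionic hydrogenation of 26 (Et3SiH, TFA, CH2Cl2, 0 °C) should give the 2-benzylphenol F11. Oxidation of F11 with Ag2O in the presence of 31 and the prolinol catalyst of step 19 would form 32 directly, which is intercepted as in step 19 to give 33.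

**Further compounds**

F1 | step 10 | 2-[5-(benzyloxy)-2-(1,3-dioxolan-2-yl)-3-methoxyphenyl]-4,4,5,5-tetramethyl-1,3,2-dioxaborolane | COc1cc(OCc2ccccc2)cc(B2OC(C)(C)C(C)(C)O2)c1C1OCCO1
F2 | step 10 | 4-(benzyloxy)-1-ethenyl-2-{[2-(trimethylsilyl)ethoxy]methoxy}benzene | C=Cc1ccc(OCc2ccccc2)cc1OCOCC[Si](C)(C)C
F3 | step 10 | 9-{2-[4-(benzyloxy)-2-{[2-(trimethylsilyl)ethoxy]methoxy}phenyl]ethyl}-9-borabicyclo[3.3.1]nonane | C1CCC2CCCC1B2CCc1ccc(OCc2ccccc2)cc1OCOCC[Si](C)(C)C
F4 | step 10 | 2-[4-(benzyloxy)-2-{[2-(trimethylsilyl)ethoxy]methoxy}phenyl]ethan-1-ol | OCCc1ccc(OCc2ccccc2)cc1OCOCC[Si](C)(C)C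
F5 | step 10 | 2-[4-(benzyloxy)-2-{[2-(trimethylsilyl)ethoxy]methoxy}phenyl]ethyl 2,4,6-triisopropylbenzoate | CC(C)c1cc(C(C)C)c(C(=O)OCCc2ccc(OCc3ccccc3)cc2OCOCC[Si](C)(C)C)c(C(C)C)c1
F6 | step 10 | (1S)-2-[4-(benzyloxy)-2-{[2-(trimethylsilyl)ethoxy]methoxy}phenyl]-1-lithioethyl 2,4,6-triisopropylbenzoate | CC(C)c1cc(C(C)C)c(C(=O)O[C@H](Cc2ccc(OCc3ccccc3)cc2OCOCC[Si](C)(C)C)[Li])c(C(C)C)c1
F7 | step 10 | lithium [5-(benzyloxy)-2-(1,3-dioxolan-2-yl)-3-methoxyphenyl]{(1S)-2-[4-(benzyloxy)-2-{[2-(trimethylsilyl)ethoxy]methoxy}phenyl]-1-[(2,4,6-triisopropylbenzoyl)oxy]ethyl}(pinacolato)borate | [Li+].CC(C)c1cc(C(C)C)c(C(=O)O[C@H](Cc2ccc(OCc3ccccc3)cc2OCOCC[Si](C)(C)C)[B-]2(c3cc(OCc4ccccc4)cc(OC)c3C3OCCO3)OC(C)(C)C(C)(C)O2)c(C(C)C)c1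
F8 | step 19 | 2-[2,3-bis(benzyloxy)-4-methoxyphenyl]acetic acid | COc1ccc(CC(=O)O)c(OCc2ccccc2)c1OCc1ccccc1
F9 | step 19 | 2-[2,3-bis(benzyloxy)-4-methoxyphenyl]acetic 2,2-dimethylpropanoic anhydride | COc1ccc(CC(=O)OC(=O)C(C)(C)C)c(OCc2ccccc2)c1OCc1ccccc1
F10 | step 19 | (3R,4S)-7-(benzyloxy)-4-{4-(benzyloxy)-2-[(3R)-7-(benzyloxy)-3,4-dihydro-2H-chromen-3-yl]-6-methoxyphenyl}-3-[2,3-bis(benzyloxy)-4-methoxyphenyl]-3,4-dihydro-2H-chromen-2-one | COc1ccc([C@@H]2C(=O)Oc3cc(OCc4ccccc4)ccc3[C@H]2c2c(OC)cc(OCc4ccccc4)cc2[C@@H]2COc3cc(OCc4ccccc4)ccc3C2)c(OCc2ccccc2)c1OCc1ccccc1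
F11 | step 16 | 5-(benzyloxy)-2-({4-(benzyloxy)-2-[(3R)-7-(benzyloxy)-3,4-dihydro-2H-chromen-3-yl]-6-methoxyphenyl}methyl)phenol | COc1cc(OCc2ccccc2)cc([C@@H]2COc3cc(OCc4ccccc4)ccc3C2)c1Cc1ccc(OCc2ccccc2)cc1O
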